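The bond on which the route rests is the interflavan bond between C4 of the middle (5-deoxy) C-ring and C8 of the catechin A-ring. In the key step a dimeric flavan-4-ol is ionised by acid. The cation at C4, benzylic and conjugated to O7 (para) and O1 of the middle unit, is captured by C8 of tetra-O-benzylcatechin on the β face, anti to the α-oriented C3 oxygen, forming the bond and the C4 stereocentre at once. The precursor is built as a procyanidin B2-type dimer: the middle unit carries a temporary O5 that steers the first coupling to C8; a C4 ketone then serves to unmask and excise O5 and becomes the leaving group.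

Key step: step 11

Remark: the target is read as epicatechin-(4β→8)-epifisetinidol-(4β→8)-catechin; T, M and B denote its top, middle and bottom flavan units, locants are those of the flavan skeleton, and α/β name the faces of the C-ring (the C2 aryl group is α in every unit).

Step 1
Reactants: 1 (−)-epicatechin
Product: 2 3,5,7,3',4'-penta-O-benzyl-(−)-epicatechin
Conditions: BnBr (6.5 equiv), NaH (6 equiv), DMF, 0 °C → rt
Reagents that add atoms: benzyl bromide, BrCc1ccccc1
Why: Exhaustive Williamson etherification of the four phenoxides and the C3 alkoxide should proceed in DMF with the halide present from the start, so that O-alkylation outruns base-induced C2 epimerisation, and no stereocentre is touched.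

Step 2
Reactants: 2 3,5,7,3',4'-penta-O-benzyl-(−)-epicatechin
Product: 3 4β-(2-ethoxyethoxy)-3,5,7,3',4'-penta-O-benzylepicatechin (2,3-cis-3,4-trans)
Conditions: DDQ (2 equiv), 2-ethoxyethanol (5 equiv), CH2Cl2, rt
Reagents that add atoms: 2-ethoxyethanol, CCOCCO
Why: DDQ benzylic oxidation abstracts hydride from C4, which is activated by O5, O7 and O1, and the alcohol should trap the cation anti to the C3 benzyloxy group to set the 3,4-trans (4β) ether.

Step 3
Reactants: 3 4β-(2-ethoxyethoxy)-penta-O-benzylepicatechin; 2 penta-O-benzylepicatechin (4 equiv)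
Product: 4 deca-O-benzylprocyanidin B2, i.e. penta-O-benzylepicatechin-(4β→8)-penta-O-benzylepicatechin (units T and M)
Conditions: TMSOTf (0.1 equiv), CH2Cl2, −78 °C; excess 2 should be recoverable
Reagents that add atoms: none
Why: In this Lewis-acid-promoted Friedel–Crafts coupling of a flavan-4-yl cation (procyanidin condensation), the cation from 3 should be attacked by C8 of 2, the most nucleophilic carbon of its phloroglucinol-type A-ring because O5 is still present, from the β face anti to the C3 benzyloxy group, which sets the 4β stereocentre of T.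

Step 4
Reactants: 4 deca-O-benzylprocyanidin B2
Product: 5 dimer with a 4β-hydroxyl on the M unit (M: 2,3-cis-3,4-trans)
Conditions: DDQ (1.5 equiv), CH2Cl2/H2O (18:1), 0 °C → rt
Reagents that add atoms: water, O
Why: DDQ benzylic oxidation with water as the trap should hydroxylate the only benzylic methylene, C4 of M (activated by O5, O7 and O1), because the C4–H of T is a shielded diarylmethine that cannot align with its two di-ortho-substituted rings; water adds anti to O3, although this centre is erased in step 5.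

Step 5
Reactants: 5 dimer with 4β-hydroxyl on M
Product: 6 dimer with a C4 ketone on M (M: (2R,3S)-2,3-cis-3,5,7,3',4'-penta-O-benzyldihydroquercetin unit)
Conditions: Dess–Martin periodinane, CH2Cl2, rt
Reagents that add atoms: none
Why: Dess–Martin oxidation of the single free secondary alcohol should give the aryl ketone under neutral conditions that do not enolise the α-benzyloxy ketone, so the 2,3-cis arrangement of M is kept.

Step 6
Reactants: 6 dimer with C4 ketone on M
Product: 7 dimer with C4 ketone and free 5-OH on M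
Conditions: MgBr2·OEt2 (3 equiv), toluene/Et2O, 40 °C
Reagents that add atoms: none
Why: In this chelation-controlled debenzylation of an aryl benzyl ether ortho to a carbonyl group, Mg2+ bridges the C4 ketone and O5 of M, so bromide should remove only this benzyl group as the vinylogous magnesium phenoxide departs, leaving the eight other aryl benzyl ethers and the aliphatic 3-O-benzyl ethers untouched.

Step 7
Reactants: 7 dimer with C4 ketone and free 5-OH on M
Product: 8 dimer with C4 ketone and 5-O-triflate on M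
Conditions: Tf2O, pyridine, CH2Cl2, −20 → 0 °C
Reagents that add atoms: trifluoromethanesulfonic anhydride, FC(F)(F)S(=O)(=O)OS(=O)(=O)C(F)(F)F
Why: O-Sulfonylation of the only free hydroxyl, the chelated phenol, should be fast with Tf2O/pyridine at low temperature, before enolisation of the ketone can compete.

Step 8
Reactants: 8 dimer with C4 ketone and 5-O-triflate on M
Product: 9 dimer whose M unit is a 5-deoxy ketone (M: 2,3-cis-3,7,3',4'-tetra-O-benzyldihydrofisetin unit)
Conditions: Pd(OAc)2 (10 mol%), dppp (10 mol%), Et3SiH (2.5 equiv), DMF, 60 °C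
Reagents that add atoms: none
Why: In this palladium-catalysed hydrodetriflation, the aryl triflate ortho to the ketone should undergo fast oxidative addition and the aryl–Pd species be reduced by the silane under neutral, homogeneous conditions, which excises the temporary O5 without epimerising C3 or cleaving benzyl ethers.

Step 9
Reactants: 9 dimer with 5-deoxy ketone M unit
Product: 10 dimer whose M unit is 3,7,3',4'-tetra-O-benzylepifisetinidol-4-ol (major epimer expected 4α, 2,3-cis-3,4-cis)
Conditions: NaBH4, THF/MeOH, 0 °C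
Reagents that add atoms: none
Why: Borohydride reduction of the aryl ketone should deliver hydride anti to the quasi-axial C3 benzyloxy group to give mainly the 3,4-cis alcohol, and either C4 epimer serves because this centre is ionised in step 11.

Step 10
Reactants: 11 (+)-catechin
Product: 12 5,7,3',4'-tetra-O-benzyl-(+)-catechin
Conditions: BnBr (4.4 equiv), K2CO3, DMF, rt
Reagents that add atoms: benzyl bromide, BrCc1ccccc1
Why: Williamson etherification under carbonate conditions should alkylate only the four phenols and leave the C3 hydroxyl and both stereocentres untouched.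

Step 11
Reactants: 10 dimeric flavan-4-ol (T–M); 12 5,7,3',4'-tetra-O-benzyl-(+)-catechin (4 equiv)
Product: 13 trideca-O-benzyl trimer, penta-O-benzylepicatechin-(4β→8)-3,7,3',4'-tetra-O-benzylepifisetinidol-(4β→8)-5,7,3',4'-tetra-O-benzylcatechin
Conditions: TMSOTf (0.3 equiv), CH2Cl2, −40 → −10 °C; 10 added slowly to 12
Reagents that add atoms: none
Why: Triflic acid released from TMSOTf ionises the benzylic C4–OH of M to a cation delocalised onto O7 (para through the A-ring) and O1, a p-quinone-methide-type ion, which C8 of 12 attacks before the Wheland intermediate loses a proton, i.e. an SN1 Friedel–Crafts alkylation in which the hydroxyl of 10 leaves as water, the only by-product. The closest known reaction type is the acid-mediated condensation of flavan-3,4-diols or 4-alkoxyflavans with flavan-3-ols used to assemble profisetinidins and procyanidins. No ring is closed. The one new stereocentre, C4 of M, is substrate-controlled: in the half-chair cation the C2 aryl group is quasi-equatorial and the cis C3 benzyloxy group quasi-axial on the α face, so the arene should add to the β face anti to O3 and give the 3,4-trans (4β) bond whatever the C4 configuration of 10. The step needs C8 over C6 selectivity in 12, secured because C8 lies between O1 and one benzyloxy group whereas C6 is buried between two, and cross- over self-coupling, secured by the excess of 12, the slow addition of 10 and the weak, resorcinol-type nucleophilicity of the M A-ring once O5 is gone. The same loss of O5 should protect the existing T–M bond from acid cleavage, since ipso-protonation at C8 of M is no longer favoured.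

Step 12
Reactants: 13 trideca-O-benzyl trimer
Product: 14 epicatechin-(4β→8)-epifisetinidol-(4β→8)-catechin (target)
Conditions: H2 (1 atm), Pd(OH)2/C, THF/MeOH/H2O, rt
Reagents that add atoms: none
Why: Catalytic hydrogenolysis should cleave all thirteen benzyl ethers, aryl and aliphatic, under neutral conditions that leave the C2–O1 bonds, the interflavan bonds and every stereocentre intact.

Compound list
1 | (−)-epicatechin, (2R,3R)-2-(3,4-dihydroxyphenyl)chromane-3,5,7-triol | Oc1cc(O)c2c(c1)O[C@H](c1ccc(O)c(O)c1)[C@H](O)C2 | starting material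
2 | 3,5,7,3',4'-penta-O-benzyl-(−)-epicatechin (2,3-cis) | c1ccccc1COc1cc(OCc3ccccc3)c2c(c1)O[C@H](c1ccc(OCc3ccccc3)c(OCc3ccccc3)c1)[C@H](OCc3ccccc3)C2 | intermediate
3 | 4β-(2-ethoxyethoxy)-3,5,7,3',4'-penta-O-benzylepicatechin (2,3-cis-3,4-trans) | c1ccccc1COc1cc(OCc3ccccc3)c2c(c1)O[C@H](c1ccc(OCc3ccccc3)c(OCc3ccccc3)c1)[C@H](OCc3ccccc3)[C@H]2OCCOCC | intermediate
4 | deca-O-benzylprocyanidin B2, penta-O-benzylepicatechin-(4β→8)-penta-O-benzylepicatechin | c1ccccc1COc1cc(OCc3ccccc3)c2c(c1)O[C@H](c1ccc(OCc3ccccc3)c(OCc3ccccc3)c1)[C@H](OCc3ccccc3)[C@H]2c1c(OCc3ccccc3)cc(OCc3ccccc3)c2c1O[C@H](c1ccc(OCc3ccccc3)c(OCc3ccccc3)c1)[C@H](OCc3ccccc3)C2 | intermediate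
5 | dimer 4 with a 4β-hydroxyl on the M unit (M: 2,3-cis-3,4-trans) | c1ccccc1COc1cc(OCc3ccccc3)c2c(c1)O[C@H](c1ccc(OCc3ccccc3)c(OCc3ccccc3)c1)[C@H](OCc3ccccc3)[C@H]2c1c(OCc3ccccc3)cc(OCc3ccccc3)c2c1O[C@H](c1ccc(OCc3ccccc3)c(OCc3ccccc3)c1)[C@H](OCc3ccccc3)[C@H]2O | intermediate
6 | dimer with C4 ketone on M (M: 2,3-cis-penta-O-benzyldihydroquercetin unit, C8-linked to C4β of T) | c1ccccc1COc1cc(OCc3ccccc3)c2c(c1)O[C@H](c1ccc(OCc3ccccc3)c(OCc3ccccc3)c1)[C@H](OCc3ccccc3)[C@H]2c1c(OCc3ccccc3)cc(OCc3ccccc3)c2c1O[C@H](c1ccc(OCc3ccccc3)c(OCc3ccccc3)c1)[C@H](OCc3ccccc3)C2=O | intermediate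
7 | dimer with C4 ketone and free 5-OH on M (nona-O-benzyl) | c1ccccc1COc1cc(OCc3ccccc3)c2c(c1)O[C@H](c1ccc(OCc3ccccc3)c(OCc3ccccc3)c1)[C@H](OCc3ccccc3)[C@H]2c1c(OCc3ccccc3)cc(O)c2c1O[C@H](c1ccc(OCc3ccccc3)c(OCc3ccccc3)c1)[C@H](OCc3ccccc3)C2=O | intermediate
8 | dimer with C4 ketone and 5-O-trifluoromethanesulfonate on M | c1ccccc1COc1cc(OCc3ccccc3)c2c(c1)O[C@H](c1ccc(OCc3ccccc3)c(OCc3ccccc3)c1)[C@H](OCc3ccccc3)[C@H]2c1c(OCc3ccccc3)cc(OS(=O)(=O)C(F)(F)F)c2c1O[C@H](c1ccc(OCc3ccccc3)c(OCc3ccccc3)c1)[C@H](OCc3ccccc3)C2=O | intermediate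
9 | dimer with 5-deoxy ketone M unit (M: 2,3-cis-3,7,3',4'-tetra-O-benzyldihydrofisetin unit) | c1ccccc1COc1cc(OCc3ccccc3)c2c(c1)O[C@H](c1ccc(OCc3ccccc3)c(OCc3ccccc3)c1)[C@H](OCc3ccccc3)[C@H]2c1c(OCc3ccccc3)ccc2c1O[C@H](c1ccc(OCc3ccccc3)c(OCc3ccccc3)c1)[C@H](OCc3ccccc3)C2=O | intermediate
10 | penta-O-benzylepicatechin-(4β→8)-3,7,3',4'-tetra-O-benzylepifisetinidol-4α-ol (major C4 epimer drawn, 2,3-cis-3,4-cis) | c1ccccc1COc1cc(OCc3ccccc3)c2c(c1)O[C@H](c1ccc(OCc3ccccc3)c(OCc3ccccc3)c1)[C@H](OCc3ccccc3)[C@H]2c1c(OCc3ccccc3)ccc2c1O[C@H](c1ccc(OCc3ccccc3)c(OCc3ccccc3)c1)[C@H](OCc3ccccc3)[C@@H]2O | intermediate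
11 | (+)-catechin, (2R,3S)-2-(3,4-dihydroxyphenyl)chromane-3,5,7-triol | Oc1cc(O)c2c(c1)O[C@H](c1ccc(O)c(O)c1)[C@@H](O)C2 | starting material
12 | 5,7,3',4'-tetra-O-benzyl-(+)-catechin (2,3-trans, free 3-OH) | c1ccccc1COc1cc(OCc3ccccc3)c2c(c1)O[C@H](c1ccc(OCc3ccccc3)c(OCc3ccccc3)c1)[C@@H](O)C2 | intermediate
13 | trideca-O-benzyl trimer, penta-O-benzylepicatechin-(4β→8)-3,7,3',4'-tetra-O-benzylepifisetinidol-(4β→8)-5,7,3',4'-tetra-O-benzylcatechin | c1ccccc1COc1cc(OCc3ccccc3)c2c(c1)O[C@H](c1ccc(OCc3ccccc3)c(OCc3ccccc3)c1)[C@H](OCc3ccccc3)[C@H]2c1c(OCc3ccccc3)ccc2c1O[C@H](c1ccc(OCc3ccccc3)c(OCc3ccccc3)c1)[C@H](OCc3ccccc3)[C@H]2c1c(OCc3ccccc3)cc(OCc3ccccc3)c2c1O[C@H](c1ccc(OCc3ccccc3)c(OCc3ccccc3)c1)[C@@H](O)C2 | intermediate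
14 | epicatechin-(4β→8)-epifisetinidol-(4β→8)-catechin, CNP0270097.1 | Oc1cc(O)c2c(c1)O[C@H](c1ccc(O)c(O)c1)[C@H](O)[C@H]2c1c(O)ccc2c1O[C@H](c1ccc(O)c(O)c1)[C@H](O)[C@H]2c1c(O)cc(O)c2c1O[C@H](c1ccc(O)c(O)c1)[C@@H](O)C2 | target

Total step count: 12. Longest linear sequence: 11 steps (1 → 2 → 3 → 4 → 5 → 6 → 7 → 8 → 9 → 10 → 13 → 14; step 10 is the side branch to 12).

Steps most likely to fail

Step 4. Hydride abstraction by DDQ may lose site selectivity on the dimer, attacking the doubly benzylic C4–H of T as well, or the M alcohol may be oxidised further and unevenly. The fallback places the C4 heteroatom on the monomer before the first coupling (orthogonal activation); it sets out from 3 and returns at 5. Exchange of the ethoxyethoxy group of 3 with 2,6-dimethylbenzenethiol (BF3·OEt2, CH2Cl2, −78 °C) would give 4β-(2,6-dimethylphenylthio)-3,5,7,3',4'-penta-O-benzylepicatechin F1. A second portion of 3 would then be coupled with F1 as the nucleophile under BF3·OEt2 at −78 °C, a hard Lewis acid that leaves the C–S bond intact, to give the 4β-arylthio dimer F2. Thiophilic activation of F2 with AgOTf in wet THF should hydrolyse the thioether to alcohol 5.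

Step 11. The cation of M may be intercepted by C8 of the T unit of a second molecule of 10 (self-condensation), or the protic conditions needed to ionise the less activated 5-deoxy alcohol may begin to scramble the T–M bond. The fallback changes the leaving group and the activation mode; it sets out from 10 and returns at 13. Treatment of 10 with excess 2-mercaptobenzothiazole and BF3·OEt2 (CH2Cl2, −40 °C), where the thiol outcompetes any arene, would give the 4β-(benzothiazol-2-ylthio) dimer F3. F3 would then be activated with AgBF4 (THF/CH2Cl2, 0 °C) in the presence of 12 under non-protic, thiophilic conditions to give 13.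

Step 1. Under NaH the polyphenolate may undergo C-benzylation of the phloroglucinol ring, C2 epimerisation through B-ring quinone-methide opening, or incomplete alkylation of the hindered C3 alkoxide. The fallback obtains the 2,3-cis series by oxidation and reduction of the robust catechin ether; it sets out from 12 and returns at 2. Dess–Martin oxidation of 12 would give (2R)-5,7,3',4'-tetra-O-benzylflavan-3-one F4. L-Selectride (THF, −78 °C), attacking anti to the C2 aryl group, should then give 5,7,3',4'-tetra-O-benzyl-(−)-epicatechin F5. Benzylation of its single hydroxyl (NaH, BnBr, DMF), now with no free phenol present, gives 2.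

Further compounds
F1 | step 4 | 4β-(2,6-dimethylphenylthio)-3,5,7,3',4'-penta-O-benzylepicatechin | c1ccccc1COc1cc(OCc3ccccc3)c2c(c1)O[C@H](c1ccc(OCc3ccccc3)c(OCc3ccccc3)c1)[C@H](OCc3ccccc3)[C@H]2Sc1c(C)cccc1C
F2 | step 4 | penta-O-benzylepicatechin-(4β→8)-[4β-(2,6-dimethylphenylthio)-penta-O-benzylepicatechin] | c1ccccc1COc1cc(OCc3ccccc3)c2c(c1)O[C@H](c1ccc(OCc3ccccc3)c(OCc3ccccc3)c1)[C@H](OCc3ccccc3)[C@H]2c1c(OCc3ccccc3)cc(OCc3ccccc3)c2c1O[C@H](c1ccc(OCc3ccccc3)c(OCc3ccccc3)c1)[C@H](OCc3ccccc3)[C@H]2Sc1c(C)cccc1C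
F3 | step 11 | penta-O-benzylepicatechin-(4β→8)-[4β-(1,3-benzothiazol-2-ylthio)-3,7,3',4'-tetra-O-benzylepifisetinidol] | c1ccccc1COc1cc(OCc3ccccc3)c2c(c1)O[C@H](c1ccc(OCc3ccccc3)c(OCc3ccccc3)c1)[C@H](OCc3ccccc3)[C@H]2c1c(OCc3ccccc3)ccc2c1O[C@H](c1ccc(OCc3ccccc3)c(OCc3ccccc3)c1)[C@H](OCc3ccccc3)[C@H]2Sc1nc4ccccc4s1
F4 | step 1 | (2R)-5,7,3',4'-tetra-O-benzylflavan-3-one | c1ccccc1COc1cc(OCc3ccccc3)c2c(c1)O[C@H](c1ccc(OCc3ccccc3)c(OCc3ccccc3)c1)C(=O)C2
F5 | step 1 | 5,7,3',4'-tetra-O-benzyl-(−)-epicatechin | c1ccccc1COc1cc(OCc3ccccc3)c2c(c1)O[C@H](c1ccc(OCc3ccccc3)c(OCc3ccccc3)c1)[C@H](O)C2
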